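**Assumption:** the stereocentre in the target is (R) (priorities OH > ring C3 > propyl > H). Which pseudo-enantiomer of the step 4 ligand gives (R) cannot be predicted; the quinine-derived one is taken provisionally and is exchanged for the quinidine-derived one if the first run shows the opposite sense.

## Retrosynthetic overview

1. Target 9 ⇒ C1′–O bond: copper-catalysed enantioconvergent hydroxylation of racemic side-chain bromide 8 with water, which sets the only stereocentre in the last step.
2. 8 ⇒ 3-butyl fimbrolide 7 by radical bromination at C1′ (the side-chain carbon on ring C3).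
3. 7 ⇒ ring O–C5 bond: bromination and oxidative cyclodehydration of 2-butyllevulinic acid 5; this forms the only ring, the butenolide.
4. 5 ⇒ ethyl acetoacetate 1 + ethyl 2-bromohexanoate 2 (acetoacetic ester synthesis).

## Route

**Step 1**
Reactants: 1 ethyl acetoacetate; 2 ethyl 2-bromohexanoate (racemic)
Product: 5 2-butyl-4-oxopentanoic acid (racemic), via keto diester 3 (not isolated), via keto diacid 4 (not isolated)
Conditions: NaOEt (1.05 equiv), EtOH, reflux, 12 h; distil off EtOH; 6 M aq HCl, reflux, 16 h
Reagents that add atoms: water (O)
Why: Acetoacetic ester synthesis, that is SN2 alkylation of the sodium enolate of 1 by the α-bromo ester 2, then acid-catalysed hydrolysis of both esters and decarboxylation of the β-keto acid; the C2 stereocentre stays racemic because it becomes sp2 in step 2.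

**Step 2**
Reactants: 5 2-butyl-4-oxopentanoic acid
Product: 7 4-bromo-3-butyl-5-(dibromomethylene)furan-2(5H)-one, via tribromo keto acid 6 (not isolated)
Conditions: Br2 (3.1 equiv), CHCl3, 0 °C to rt; evaporate; conc. H2SO4, 105 °C, 25 min; pour onto ice
Reagents that add atoms: bromine (BrBr)
Why: Acid-catalysed α-bromination of the ketone (once at C3, twice at C5), then sulfuric-acid-mediated cyclodehydration in which the carboxyl oxygen closes the O–C5 bond, with dehydrogenation by hot H2SO4 to the conjugated ylidene-butenolide; this is the classical brominated-levulinic-acid cyclisation to fimbrolides and creates no stereocentre.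

**Step 3**
Reactants: 7 4-bromo-3-butyl-5-(dibromomethylene)furan-2(5H)-one
Product: 8 racemic 4-bromo-3-(1-bromobutyl)-5-(dibromomethylene)furan-2(5H)-one
Conditions: NBS (1.05 equiv), (PhCO2)2 (5 mol%), PhCF3, visible-light lamp, reflux
Reagents that add atoms: N-bromosuccinimide (O=C1CCC(=O)N1Br)
Why: Wohl–Ziegler bromination is selective for the C1′–H because its radical is delocalised over the brominated dienone, and the fully substituted electron-poor alkenes do not add bromine; the stereocentre is formed racemic on purpose since both enantiomers are used in step 4.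

**Step 4**
Reactants: 8 racemic 4-bromo-3-(1-bromobutyl)-5-(dibromomethylene)furan-2(5H)-one
Product: 9 (R)-4-bromo-5-(dibromomethylene)-3-(1-hydroxybutyl)furan-2(5H)-one
Conditions: CuBr·SMe2 (10 mol%), L* (12 mol%), H2O (5 equiv), Cs2CO3 (1.2 equiv), EtOAc, 0 °C, argon, dark. L* = N-(9-deoxy-epi-quinin-9-yl)-2-[bis(3,5-di-tert-butylphenyl)phosphino]benzamide, a chiral anionic N,N,P ligand after amide deprotonation.
Reagents that add atoms: water (O)
Why: Proposed new method: copper-catalysed enantioconvergent radical hydroxylation of a racemic secondary allylic-type bromide with water, in which monovalent copper bound to deprotonated L* abstracts bromine from either enantiomer of 8 to give one planar, butenolide-conjugated (aryl-like) radical, the resulting divalent copper bromide exchanges Br for OH (water/Cs2CO3), and stereodetermining radical capture followed by C–O reductive elimination from trivalent copper gives the alcohol with the (R) centre set by the ligand pocket (propyl versus flat ring discrimination, as for 1-arylalkyl radicals); C1′ is the only radical terminus whose coupling restores the conjugated ylidene-butenolide and the three vinylic C–Br bonds are inert to monovalent copper at 0 °C; the closest known reaction type is the copper/chiral anionic N,N,P-ligand enantioconvergent radical C–N and C–O cross-coupling of racemic secondary benzylic and α-carbonyl halides with amines, sulfoximines and oximes, not shown with water on a polybrominated butenolide-substituted carbinyl bromide.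

## Compound list

1 | ethyl acetoacetate (ethyl 3-oxobutanoate) | CCOC(=O)CC(C)=O | starting material
2 | ethyl 2-bromohexanoate (racemic) | CCCCC(Br)C(=O)OCC | starting material
3 | diethyl 2-acetyl-3-butylbutanedioate (racemic diastereomer mixture) | CCCCC(C(=O)OCC)C(C(C)=O)C(=O)OCC | intermediate
4 | 2-acetyl-3-butylbutanedioic acid (racemic diastereomer mixture) | CCCCC(C(O)=O)C(C(C)=O)C(O)=O | intermediate
5 | 2-butyl-4-oxopentanoic acid (racemic) | CCCCC(CC(C)=O)C(O)=O | intermediate
6 | 3,5,5-tribromo-2-butyl-4-oxopentanoic acid (diastereomer mixture) | CCCCC(C(O)=O)C(Br)C(=O)C(Br)Br | intermediate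
7 | 4-bromo-3-butyl-5-(dibromomethylene)furan-2(5H)-one | CCCCC1=C(Br)C(=C(Br)Br)OC1=O | intermediate
8 | racemic 4-bromo-3-(1-bromobutyl)-5-(dibromomethylene)furan-2(5H)-one | CCCC(Br)C1=C(Br)C(=C(Br)Br)OC1=O | intermediate
9 | (R)-4-bromo-5-(dibromomethylene)-3-(1-hydroxybutyl)furan-2(5H)-one | CCC[C@@H](O)C1=C(Br)C(=C(Br)Br)OC1=O | target

## Step count and risk

Total step count: 4. Longest linear sequence: 4 steps (from 1 and 2). Step 3 is judged the least risky, because side-chain Wohl–Ziegler bromination is the standard way to functionalise 3-alkyl fimbrolides.

**Step 4 (proposed new step; most likely to fail).** The risks are low enantioselectivity, base-induced elimination of HBr to the 3-(but-1-enyl) diene, and attack of hydroxide on the lactone. The fallback uses known chemistry and sets out from 8. Solvolysis in aqueous DMSO (DMSO/H2O 4:1, 50 °C) gives racemic 4-bromo-5-(dibromomethylene)-3-(1-hydroxybutyl)furan-2(5H)-one F5. Preparative chiral SFC (amylose tris(3,5-dimethylphenylcarbamate) phase, CO2/iPrOH) separates it into 9 and the unwanted (S)-4-bromo-5-(dibromomethylene)-3-(1-hydroxybutyl)furan-2(5H)-one F6. The fallback comes back to the route at 9.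

**Step 2.** The one-pot tribromination and hot-H2SO4 oxidative cyclisation is precedented but low-yielding, and gives mixtures with the mono-bromomethylene analogue. The fallback sets out from 5 and adjusts the halogenation after the ring is made. Br2 (2.0 equiv) in CHCl3 gives 3,5-dibromo-2-butyl-4-oxopentanoic acid F2. Conc. H2SO4 at 100 °C cyclises it to (Z)-4-bromo-5-(bromomethylene)-3-butylfuran-2(5H)-one F3. Br2 (1.05 equiv) in CH2Cl2 adds across the exocyclic alkene to give 4,5-dibromo-3-butyl-5-(dibromomethyl)furan-2(5H)-one F4. Et3N (1.1 equiv) in CH2Cl2 at 0 °C then eliminates HBr. The fallback comes back to the route at 7.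

**Step 1.** SN2 alkylation with the secondary α-bromo ester 2 competes with E2 elimination and dialkylation, and the telescoped hydrolysis of the hindered ester is slow. The fallback sets out from 2 and replaces enolate alkylation by a radical C–C coupling. Visible-light photoredox addition of 2 to isopropenyl acetate (Ir(ppy)3 1 mol%, blue LEDs, MeCN, rt) gives ethyl 2-butyl-4-oxopentanoate F1; the adduct collapses to the methyl ketone with loss of acetyl bromide, which is hydrolysed on work-up. Hydrolysis of F1 in 6 M aq HCl at reflux then comes back to the route at 5.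

## Further compounds

F1 | step 1 | ethyl 2-butyl-4-oxopentanoate (racemic) | CCCCC(CC(C)=O)C(=O)OCC
F2 | step 2 | 3,5-dibromo-2-butyl-4-oxopentanoic acid (diastereomer mixture) | CCCCC(C(O)=O)C(Br)C(=O)CBr
F3 | step 2 | (Z)-4-bromo-5-(bromomethylene)-3-butylfuran-2(5H)-one | CCCCC1=C(Br)/C(=C/Br)OC1=O
F4 | step 2 | 4,5-dibromo-3-butyl-5-(dibromomethyl)furan-2(5H)-one (racemic) | CCCCC1=C(Br)C(Br)(C(Br)Br)OC1=O
F5 | step 4 | racemic 4-bromo-5-(dibromomethylene)-3-(1-hydroxybutyl)furan-2(5H)-one | CCCC(O)C1=C(Br)C(=C(Br)Br)OC1=O
F6 | step 4 | (S)-4-bromo-5-(dibromomethylene)-3-(1-hydroxybutyl)furan-2(5H)-one | CCC[C@H](O)C1=C(Br)C(=C(Br)Br)OC1=O
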